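# Proposed synthesis of CNP0303209.1: ring A from a 4‑methoxy‑2‑pyrone by lactone opening and Claisen closure

## The problem

The target is a diarylmethane in which an acylphloroglucinol (ring A) and a 5,7‑dihydroxy‑2,2,6‑trimethylchroman‑4‑one (ring B with its fused pyranone) are joined by one methylene between ring A carbon a5 and chromanone C8. Both benzene rings are hexasubstituted, so every substituent must be placed with full regiocontrol. In ring A (a1 acyl carbon, a2 C–OH, a3 C–CH3, a4 C–OCH3, a5 C–CH2, a6 C–OH) only the a4 oxygen is methylated. In ring B the pyran oxygen must sit on C8a, next to the bridge, and not next to the C6 methyl group. The only stereocentre is the (R) carbon of the 2‑methylbutanoyl chain; nothing in the molecule can induce it, so it must be bought in and then kept from enolising, because it is α to a ketone. The fragile points are: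
- the α‑hydrogen of that stereocentre (strong base, hot acid);
- the chromanone, which can open by retro‑oxa‑Michael reaction and, with a free C5 hydroxyl, reclose on the other oxygen so that the C6 and C8 substituents change places (Wessely–Moser‑type isomerisation);
- the electron‑rich phenols, which must be told apart from the single methyl ether without ever cleaving an aryl methyl ether selectively.

The key step rests on the ring A pattern a1(acyl)–a2(O)–a3(C)–a4(OMe)–a5(C)–a6(O), a tetraketide folded head to tail. Atoms a6, a5, a4, a3 and a2 are C2 to C6 of a 4‑methoxy‑2‑pyrone and a1 is the methylene of a 2‑oxoalkyl arm on C6, so breaking the lactone C–O bond and joining a1 to a6 turns one ring into the other.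

## Retrosynthesis

**18 to 17.** The last operation is the release of the two ring B phenols, so the two benzyl–oxygen bonds of target 18 are cut to give dibenzyl ether 17. Benzyl is preferred to a second kind of methyl ether (no selective demethylation next to the a4 methoxyl is possible) and to silyl groups (lost in the basic key step). The forward reaction must be neutral and must spare two chelated aryl ketones and the α‑stereocentre.

**17 to 15 (key cut).** The a1–a6 bond of ring A is cut and the a6 oxygen is returned to a lactone, which leads to 4‑methoxy‑2‑pyrone 15; the ring‑opened methyl ester 16 lies on the way. This removes a hexasubstituted arene with three differentiated oxygens in one step and turns the regiochemical problem of ring A into the substitution pattern of a pyrone, which is fixed by construction. Cutting a1–C(acyl) instead (Friedel–Crafts acylation) would require a ring A with three distinguishable oxygens first. The forward reaction must open the lactone with methoxide, close by Claisen and not by aldol condensation, and leave the stereocentre and ring B alone. The C5 benzyl ether of ring B ensures that a chromanone that opens under base can only reclose as it was.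

**15 to 14.** The O–CH3 bond is cut. Methylation is placed at the pyrone stage because the C4 hydroxyl of 14 is by far the most acidic group present and ring B carries no free hydroxyl, whereas on the finished arene a4–OH would have to be distinguished from a2–OH and a6–OH. The forward reaction must prefer the C4 oxygen to the lactone carbonyl oxygen and must not touch the arm methylene.

**14 to 6 and 12.** The bond between pyrone C3 and the bridging methylene is cut. This gives hydroxypyrone 6, whose C3 is its most acidic carbon, and aldehyde 12, whose formyl carbon becomes the bridge. The neighbouring cut, methylene to C8 with ring B as the nucleophile, would need free ring B phenols and an electrophilic pyrone methylene, which invites homodimers and leaves no clean way to benzylate afterwards. The forward reaction must form a C–C and not a C–O bond and must leave the hindered side‑chain ketone alone.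

**6 to 3 and 5; 5 to 4.** The bond between the arm methylene and its carbonyl is cut, which gives the simple pyrone 3 and Weinreb amide 5 of acid 4. This bond is made before the fragments are joined, not after: the strong base it needs would otherwise enolise the chromanone of ring B. The forward reaction must deprotonate only the C6 methyl of 3 (after the hydroxyl) and must not enolise the amide.

**3 to 2 to 1.** The lactone C–O bond and then the C–CO2H bond are cut; pyrone 3 comes from diketo acid 2 and this from diketone 1 by carboxylation at a terminal methyl group. All carbons of ring A except a1 and the acyl chain are thus traced to 1 and one carbon from carboxylation.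

**12 to 11 to 10 to 7 and 8.** The two benzyl groups are removed (11), then the C8–CHO bond (10). Finally the chromanone is opened at O1–C2 and C4–C4a, through enone 9, to 2‑methylphloroglucinol 7 and 3‑methylbut‑2‑enoic acid 8. Formylation is placed after the annulation because C8 is then the only free ring position. Benzylation is placed last so that no benzyl ether meets strong acid. The forward annulation must close on the oxygen remote from the methyl group; this is the one regiochemical decision in the ring B branch.

## Roads not taken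

**Alternative 1:** Ring B is cut at C8–C8a and C6–C7 and assembled last by benzannulation. Heating cyclobutenone A2 with siloxyalkyne A3, which already carries a ring A arene on its propargylic carbon, would open the four‑membered ring to a vinylketene, add the alkyne, open again and close by 6π electrocyclisation to phenol A1.
- Merit: the three ring B oxygens emerge fully differentiated (free at C8a, silyl at C7, benzyl at C5), so the pyranone can later close on C8a without ambiguity. In this respect it is better than the chosen plan, which relies on a chelation bias in step 5.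
- Weak points: A1 lacks the chromanone carbons on ring B and the acyl group on ring A. Two Friedel–Crafts acylations would have to distinguish two electron‑rich rings, each with one free position, under Lewis acids that threaten the silyl and benzyl ethers and expose the stereocentre to acid. A2 and A3 are multi‑step compounds, and ring A must be built and differentiated separately.
- Comparison: the chosen plan sets against the one advantage the fact that 10 has a single free position after step 5, and a fallback that strengthens the bias. In step count and in handling of the stereocentre it is shorter and safer.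

**Alternative 2:** The pyran ring is cut at C4–C4a. Propargyl ether A5 would, on heating, undergo aryl propargyl ether Claisen rearrangement to C4a, a hydrogen shift and oxa‑6π electrocyclisation to chromene A4.
- Merit: the step is thermal and neutral, and because the ether oxygen is in place before the ring closes and C8 is blocked, the pyran ring can form only one way. This is as good as or better than step 5 of the chosen plan.
- Weak points: A4 is a 2H‑chromene, not a chroman‑4‑one, so oxygen must still be put on C4 by Markovnikov oxygenation of a hindered double bond and oxidation, in a molecule with four benzyl ethers. A5 presupposes a ring B in which only the C8a oxygen is free, so the differentiation problem is moved and not solved. The whole diarylmethane, ring A and stereocentre included, must exist beforehand, and the road says nothing on how.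
- Comparison: the chosen plan obtains the chromanone oxidation level directly in step 5 and spends its key step on ring A, the harder ring.

**Alternative 3:** Ring A is cut at a5–a6 and a1–a2. The enolate of glutaconic anhydride A7 would add to the ethoxy‑bearing carbon of ynone A8, the resulting allenolate would acylate on the anhydride carbonyl, and decarboxylation would give arene A6.
- Merits: this is more convergent than the chosen plan; ring A arrives with its acyl group in one intermolecular step and no lactone has to be opened. The a6 ethyl ether of A6 is ortho to the acyl group, so its chelation‑assisted cleavage could be merged with the debenzylation, a real economy.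
- Weak points: the nucleophilic carbon of A7 carries the bulky arylmethyl group, so the Michael addition is a crowded intermolecular step, and A7 itself is not simple to make. The stereocentre of A8 is α to an ynone carbonyl and meets the stoichiometric enolate unprotected, whereas in 15 the adjoining ketone is buried in an enolate. A6 also carries a surplus O‑alkyl group.
- Comparison: the chosen plan sets against the convergence an intramolecular closure of a known type whose regiochemistry is fixed by the pyrone skeleton, and a shielded stereocentre.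

Key step: step 10

Remark on the chemistry: pyrone 3 is prepared and not bought, and acid 4 is taken as available in high enantiomeric purity; the route creates no further stereocentre.

## Route

Step 1
Reactants: 1 3‑methylpentane‑2,4‑dione
Product: 2 4‑methyl‑3,5‑dioxohexanoic acid
Conditions: LiN(iPr)2 (2.2 equiv), THF, −78 to 0 °C; CO2, −78 °C; aq. HCl, 0 °C
Reagents that add atoms: carbon dioxide, O=C=O
Why: After double deprotonation the more reactive carbanion sits on a terminal methyl group, which alone is carboxylated (carboxylation of a doubly deprotonated β‑diketone); the β‑keto acid decarboxylates on warming and is therefore kept cold and used crude.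

Step 2
Reactants: 2 4‑methyl‑3,5‑dioxohexanoic acid
Product: 3 4‑hydroxy‑5,6‑dimethyl‑2H‑pyran‑2‑one
Conditions: 1,1'‑carbonyldiimidazole, THF, rt; aq. HCl
Reagents that add atoms: none
Why: Activation of the acid and attack of the enol oxygen of the distal ketone close the six‑membered enol lactone (lactonisation of a 3,5‑dioxo acid), which tautomerises to the 4‑hydroxy‑2‑pyrone.

Step 3
Reactants: 4 (2R)‑2‑methylbutanoic acid
Product: 5 (2R)‑N‑methoxy‑N,2‑dimethylbutanamide
Conditions: 1,1'‑carbonyldiimidazole, CH2Cl2, 0 °C to rt; MeNHOMe·HCl, rt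
Reagents that add atoms: N,O‑dimethylhydroxylamine hydrochloride, CNOC.Cl
Why: Weinreb amide formation through the acyl imidazolide uses no base strong enough to remove the α‑hydrogen, so the (R) centre of 4 is carried over unchanged.

Step 4
Reactants: 3 4‑hydroxy‑5,6‑dimethyl‑2H‑pyran‑2‑one; 5 (2R)‑N‑methoxy‑N,2‑dimethylbutanamide
Product: 6 4‑hydroxy‑5‑methyl‑6‑[(3R)‑3‑methyl‑2‑oxopentyl]‑2H‑pyran‑2‑one
Conditions: 3 (1.2 equiv), LiN(iPr)2 (2.0 equiv per 3), THF–DMPU, −78 to −20 °C; 5, −78 to 0 °C; aq. HCl
Reagents that add atoms: none
Why: Doubly deprotonated 3 (hydroxyl first, then the C6 methyl, the only alkyl position vinylogous to the lactone carbonyl) is C‑acylated by the Weinreb amide, a known reaction of 4‑hydroxy‑6‑methyl‑2‑pyrones with acyl donors; because a Weinreb amide releases its ketone only on quench, no excess base meets the product, and the (R) centre is retained.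

Step 5
Reactants: 7 2‑methylbenzene‑1,3,5‑triol (2‑methylphloroglucinol); 8 3‑methylbut‑2‑enoic acid
Product: 10 5,7‑dihydroxy‑2,2,6‑trimethylchroman‑4‑one, via aryl enone 9 (not isolated)
Conditions: P2O5, MeSO3H, 70 °C
Reagents that add atoms: none
Why: Friedel–Crafts acylation at one of the two equivalent free positions of 7 gives enone 9, which closes by acid‑catalysed oxa‑Michael addition; the hydroxyl flanked by the methyl group is held in the stronger chelate to the ketone, so ring closure should occur mainly through the hydroxyl next to the unsubstituted carbon and give the 6‑methyl isomer with C8 free, any 8‑methyl isomer being removed by chromatography or crystallisation.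

Step 6
Reactants: 10 5,7‑dihydroxy‑2,2,6‑trimethylchroman‑4‑one
Product: 11 5,7‑dihydroxy‑2,2,6‑trimethyl‑4‑oxochromane‑8‑carbaldehyde
Conditions: Cl2CHOMe, TiCl4, CH2Cl2, −10 °C to rt; aq. HCl
Reagents that add atoms: dichloromethyl methyl ether, COC(Cl)Cl; water, O
Why: Rieche formylation, well known for acylphloroglucinols; the titanium phenoxide of the C7 hydroxyl directs the electrophile to C8, the only unsubstituted ring carbon, and aqueous work‑up releases the aldehyde.

Step 7
Reactants: 11 5,7‑dihydroxy‑2,2,6‑trimethyl‑4‑oxochromane‑8‑carbaldehyde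
Product: 12 5,7‑bis(benzyloxy)‑2,2,6‑trimethyl‑4‑oxochromane‑8‑carbaldehyde
Conditions: BnBr, K2CO3, Bu4NI (cat.), DMF, 60 °C
Reagents that add atoms: benzyl bromide, BrCc1ccccc1
Why: Williamson benzylation of the two chelated phenols needs warm DMF and iodide catalysis but meets no competing nucleophile, since the ring is fully substituted and the aldehyde cannot enolise; the C5 benzyl ether later prevents the chromanone from reclosing on the wrong oxygen.

Step 8
Reactants: 6 4‑hydroxy‑5‑methyl‑6‑[(3R)‑3‑methyl‑2‑oxopentyl]‑2H‑pyran‑2‑one; 12 5,7‑bis(benzyloxy)‑2,2,6‑trimethyl‑4‑oxochromane‑8‑carbaldehyde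
Product: 14 3‑{[5,7‑bis(benzyloxy)‑2,2,6‑trimethyl‑4‑oxochroman‑8‑yl]methyl}‑4‑hydroxy‑5‑methyl‑6‑[(3R)‑3‑methyl‑2‑oxopentyl]‑2H‑pyran‑2‑one, via arylidene pyrandione 13 (not isolated)
Conditions: diethyl 2,6‑dimethyl‑1,4‑dihydropyridine‑3,5‑dicarboxylate (Hantzsch ester, 1.1 equiv), L‑proline (20 mol%), CH2Cl2, rt to 40 °C
Reagents that add atoms: none
Why: Three‑component reductive alkylation of a 4‑hydroxy‑2‑pyrone: proline‑catalysed Knoevenagel condensation at pyrone C3, the most acidic carbon of 6, gives 13, whose exocyclic double bond takes hydride from the Hantzsch ester before a second pyrone can add; the new bond is therefore C–C and not C–O, and the hindered side‑chain ketone with its (R) centre is not engaged.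

Step 9
Reactants: 14 3‑{[5,7‑bis(benzyloxy)‑2,2,6‑trimethyl‑4‑oxochroman‑8‑yl]methyl}‑4‑hydroxy‑5‑methyl‑6‑[(3R)‑3‑methyl‑2‑oxopentyl]‑2H‑pyran‑2‑one
Product: 15 3‑{[5,7‑bis(benzyloxy)‑2,2,6‑trimethyl‑4‑oxochroman‑8‑yl]methyl}‑4‑methoxy‑5‑methyl‑6‑[(3R)‑3‑methyl‑2‑oxopentyl]‑2H‑pyran‑2‑one
Conditions: Me2SO4 (1.05 equiv), K2CO3 (1.0 equiv), acetone, rt to 40 °C
Reagents that add atoms: dimethyl sulfate, COS(=O)(=O)OC
Why: The pyrone hydroxyl, a vinylogous acid, is the only group ionised by one equivalent of K2CO3, and its potassium salt is methylated by dimethyl sulfate mainly on the C4 oxygen to give the 4‑methoxy‑2‑pyrone (Williamson‑type O‑methylation); the arm methylene stays protonated while pyronate is present and only hydrogen carbonate is left at the end.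

Step 10
Reactants: 15 3‑{[5,7‑bis(benzyloxy)‑2,2,6‑trimethyl‑4‑oxochroman‑8‑yl]methyl}‑4‑methoxy‑5‑methyl‑6‑[(3R)‑3‑methyl‑2‑oxopentyl]‑2H‑pyran‑2‑one
Product: 17 (2R)‑1‑[3‑{[5,7‑bis(benzyloxy)‑2,2,6‑trimethyl‑4‑oxochroman‑8‑yl]methyl}‑2,6‑dihydroxy‑4‑methoxy‑5‑methylphenyl]‑2‑methylbutan‑1‑one, via ring‑opened methyl ester 16 (not isolated)
Conditions: Mg(OMe)2 (excess), MeOH (anhydrous), reflux; aq. HCl, 0 °C
Reagents that add atoms: none
Why: Methoxide from Mg(OMe)2 adds to the lactone carbonyl (a6) of 15 and the ring opens to methyl ester 16, held as the magnesium chelate of its 1,3‑diketone. The central methylene of that diketone (a1) attacks the ester carbon in a Claisen (Dieckmann‑type) condensation, methoxide leaves and the cyclohexenetrione enolises to arene 17; the closest known reaction type is the base‑induced recyclisation of 6‑(2‑oxoalkyl)‑4‑oxygenated 2‑pyrones to acylphloroglucinols. Ring A closes by 6‑exo‑trig attack on the ester carbonyl. No stereocentre is formed, and the existing (R) centre lies next to a ketone that stays inside a chelated enolate throughout, which makes its hydrogen the least acidic α‑hydrogen present. The step needs Claisen closure to win over aldol closure and over retro‑Claisen loss of the arm: the aldol path is shut because the carbon that would have to attack the side‑chain ketone carries the arylmethyl group and is part of a methyl enol ether, so no arene can arise from it, while the enol ether double bond of 16 keeps the pyrone geometry with ester and diketone chain on the same side. Anhydrous Mg(OMe)2 is used so that the lactone opens to an ester and not to an unreactive carboxylate, and the magnesium chelate shields the side‑chain ketone from methoxide. Should the chromanone of ring B open by retro‑oxa‑Michael reaction, the C5 benzyl ether leaves only the C8a oxygen for reclosure, which takes place on acidification.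

Step 11
Reactants: 17 (2R)‑1‑[3‑{[5,7‑bis(benzyloxy)‑2,2,6‑trimethyl‑4‑oxochroman‑8‑yl]methyl}‑2,6‑dihydroxy‑4‑methoxy‑5‑methylphenyl]‑2‑methylbutan‑1‑one
Product: 18 (2R)‑1‑[3‑[(5,7‑dihydroxy‑2,2,6‑trimethyl‑4‑oxochroman‑8‑yl)methyl]‑2,6‑dihydroxy‑4‑methoxy‑5‑methylphenyl]‑2‑methylbutan‑1‑one
Conditions: H2 (1 atm), 10% Pd/C, EtOAc, rt
Reagents that add atoms: none
Why: Hydrogenolysis of the two aryl benzyl ethers in a neutral solvent should leave the chelated, electron‑rich aryl ketones, the diarylmethane and the α‑stereocentre untouched and give the target.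

## Compound list

1 | 3‑methylpentane‑2,4‑dione | CC(=O)C(C)C(C)=O | starting material
2 | 4‑methyl‑3,5‑dioxohexanoic acid | CC(=O)C(C)C(=O)CC(O)=O | intermediate
3 | 4‑hydroxy‑5,6‑dimethyl‑2H‑pyran‑2‑one | CC1=C(C)C(O)=CC(=O)O1 | intermediate
4 | (2R)‑2‑methylbutanoic acid | CC[C@@H](C)C(O)=O | starting material
5 | (2R)‑N‑methoxy‑N,2‑dimethylbutanamide | CC[C@@H](C)C(=O)N(C)OC | intermediate
6 | 4‑hydroxy‑5‑methyl‑6‑[(3R)‑3‑methyl‑2‑oxopentyl]‑2H‑pyran‑2‑one | CC[C@@H](C)C(=O)CC1=C(C)C(O)=CC(=O)O1 | intermediate
7 | 2‑methylbenzene‑1,3,5‑triol (2‑methylphloroglucinol) | Cc1c(O)cc(O)cc1O | starting material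
8 | 3‑methylbut‑2‑enoic acid | CC(C)=CC(O)=O | starting material
9 | 3‑methyl‑1‑(2,4,6‑trihydroxy‑3‑methylphenyl)but‑2‑en‑1‑one | CC(C)=CC(=O)c1c(O)cc(O)c(C)c1O | intermediate (not isolated)
10 | 5,7‑dihydroxy‑2,2,6‑trimethylchroman‑4‑one | CC1(C)CC(=O)c2c(O)c(C)c(O)cc2O1 | intermediate
11 | 5,7‑dihydroxy‑2,2,6‑trimethyl‑4‑oxochromane‑8‑carbaldehyde | CC1(C)CC(=O)c2c(O)c(C)c(O)c(C=O)c2O1 | intermediate
12 | 5,7‑bis(benzyloxy)‑2,2,6‑trimethyl‑4‑oxochromane‑8‑carbaldehyde | CC1(C)CC(=O)c2c(OCc3ccccc3)c(C)c(OCc3ccccc3)c(C=O)c2O1 | intermediate
13 | 3‑{[5,7‑bis(benzyloxy)‑2,2,6‑trimethyl‑4‑oxochroman‑8‑yl]methylidene}‑5‑methyl‑6‑[(3R)‑3‑methyl‑2‑oxopentyl]‑2H‑pyran‑2,4(3H)‑dione (alkene geometry not defined) | CC[C@@H](C)C(=O)CC1=C(C)C(=O)C(=Cc2c(OCc3ccccc3)c(C)c(OCc3ccccc3)c3c2OC(C)(C)CC3=O)C(=O)O1 | intermediate (not isolated)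
14 | 3‑{[5,7‑bis(benzyloxy)‑2,2,6‑trimethyl‑4‑oxochroman‑8‑yl]methyl}‑4‑hydroxy‑5‑methyl‑6‑[(3R)‑3‑methyl‑2‑oxopentyl]‑2H‑pyran‑2‑one | CC[C@@H](C)C(=O)CC1=C(C)C(O)=C(Cc2c(OCc3ccccc3)c(C)c(OCc3ccccc3)c3c2OC(C)(C)CC3=O)C(=O)O1 | intermediate
15 | 3‑{[5,7‑bis(benzyloxy)‑2,2,6‑trimethyl‑4‑oxochroman‑8‑yl]methyl}‑4‑methoxy‑5‑methyl‑6‑[(3R)‑3‑methyl‑2‑oxopentyl]‑2H‑pyran‑2‑one | CC[C@@H](C)C(=O)CC1=C(C)C(OC)=C(Cc2c(OCc3ccccc3)c(C)c(OCc3ccccc3)c3c2OC(C)(C)CC3=O)C(=O)O1 | intermediate
16 | methyl (2E,8R)‑2‑{[5,7‑bis(benzyloxy)‑2,2,6‑trimethyl‑4‑oxochroman‑8‑yl]methyl}‑3‑methoxy‑4,8‑dimethyl‑5,7‑dioxodec‑2‑enoate (both C4 epimers; present as its magnesium enolate) | CC[C@@H](C)C(=O)CC(=O)C(C)/C(OC)=C(/Cc1c(OCc2ccccc2)c(C)c(OCc2ccccc2)c2c1OC(C)(C)CC2=O)C(=O)OC | intermediate (not isolated)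
17 | (2R)‑1‑[3‑{[5,7‑bis(benzyloxy)‑2,2,6‑trimethyl‑4‑oxochroman‑8‑yl]methyl}‑2,6‑dihydroxy‑4‑methoxy‑5‑methylphenyl]‑2‑methylbutan‑1‑one | CC[C@@H](C)C(=O)c1c(O)c(C)c(OC)c(Cc2c(OCc3ccccc3)c(C)c(OCc3ccccc3)c3c2OC(C)(C)CC3=O)c1O | intermediate
18 | (2R)‑1‑[3‑[(5,7‑dihydroxy‑2,2,6‑trimethyl‑4‑oxochroman‑8‑yl)methyl]‑2,6‑dihydroxy‑4‑methoxy‑5‑methylphenyl]‑2‑methylbutan‑1‑one | CC[C@@H](C)C(=O)c1c(O)c(C)c(OC)c(Cc2c(O)c(C)c(O)c3c2OC(C)(C)CC3=O)c1O | target

## Step count and least certain steps

Total: 11 steps. Longest linear sequence: 7 steps (steps 1, 2, 4, 8, 9, 10, 11 from 1; equally steps 5, 6, 7, 8, 9, 10, 11 from 7).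

**Step 10 (key step).** The arm methylene of 15 is deprotonated before methoxide adds, and the resulting delocalised anion makes the lactone carbonyl a poor electrophile, so ring opening may stall. Alternatively methoxide may attack the side‑chain ketone and the arm is lost by retro‑Claisen cleavage. Base‑induced opening of the ring B chromanone is a further hazard. The fallback builds ring A by classical means and joins the rings afterwards. It sets out from 4 and 7. Acid 4 is converted with oxalyl chloride into (2R)‑2‑methylbutanoyl chloride F1, which acylates 7 (AlCl3, CH2Cl2–PhNO2, 0 °C) to (2R)‑2‑methyl‑1‑(2,4,6‑trihydroxy‑3‑methylphenyl)butan‑1‑one F2. The hydroxyl para to the acyl group, the only one not chelated, is methylated (Me2SO4, one equivalent, K2CO3, acetone) to (2R)‑1‑(2,6‑dihydroxy‑4‑methoxy‑3‑methylphenyl)‑2‑methylbutan‑1‑one F3. The single free ring position of F3 is then alkylated reductively with aldehyde 12 (Et3SiH, CF3CO2H, CH2Cl2, 0 °C), which returns to the route at 17.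

**Step 5.** Ring closure may take place through the hydroxyl next to the methyl group, or the two chromanones may equilibrate in the acid, because the selection rests only on a hydrogen‑bond preference; the result would be the 8‑methyl isomer. The fallback introduces the aldehyde before the pyranone. It sets out from 7, which is formylated (POCl3, DMF; aqueous hydrolysis; Vilsmeier–Haack) to 2,4,6‑trihydroxy‑3‑methylbenzaldehyde F4. Acylation and cyclisation of F4 with 8 (P2O5, MeSO3H) should give 11 directly, where the route is rejoined. In that intermediate each hydroxyl next to the methyl group is tied in a chelate (one to the formyl group, one to the new ketone), and only the oxygen para to the methyl group is left to close the ring.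

**Step 4.** The sparingly soluble doubly deprotonated pyrone may add slowly to the α‑branched amide and act as a base instead, removing the α‑hydrogen of 5 (loss of configurational purity) or attacking its N‑methoxy group. The fallback changes acylation into aldol addition and oxidation. It sets out from 5, which is reduced (LiAlH4, THF, −78 °C) to (2R)‑2‑methylbutanal F5 and added at once to doubly deprotonated 3 at −78 °C. This gives 4‑hydroxy‑6‑[(3R)‑2‑hydroxy‑3‑methylpentyl]‑5‑methyl‑2H‑pyran‑2‑one F6 as a mixture of carbinol epimers. Oxidation (Dess–Martin periodinane, NaHCO3, CH2Cl2) returns to the route at 6.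

**Step 8.** Knoevenagel condensation of the doubly ortho‑substituted, electron‑rich aldehyde may be slow, and a second pyrone may add to 13 before hydride transfer. The fallback uses ring B as a benzylic cation precursor. It sets out from 12, whose aldehyde is reduced selectively (NaBH4, MeOH–THF, −20 °C) to 5,7‑bis(benzyloxy)‑8‑(hydroxymethyl)‑2,2,6‑trimethylchroman‑4‑one F7. Acid‑catalysed C3‑benzylation of 6 with F7 (TsOH cat., ClCH2CH2Cl, rt to 40 °C; Friedel–Crafts‑type alkylation of a 4‑hydroxypyrone by a benzylic alcohol) returns to the route at 14.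

**Step 9.** Methylation may occur at the lactone carbonyl oxygen (2‑methoxy‑4‑pyranone isomer) or, once the pyronate is consumed, at the arm. The fallback moves the methylation behind the ring change. It sets out from 14, which is treated with Mg(OMe)2 in MeOH as in step 10 (the aldol path remains blocked by the C3 substituent) to give (2R)‑1‑[3‑{[5,7‑bis(benzyloxy)‑2,2,6‑trimethyl‑4‑oxochroman‑8‑yl]methyl}‑2,4,6‑trihydroxy‑5‑methylphenyl]‑2‑methylbutan‑1‑one F8. Its a4 hydroxyl, para to the acyl group and the only one in ring A not chelated, is methylated (Me2SO4, one equivalent, K2CO3, acetone), which returns to the route at 17.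

## Further compounds

F1 | step 10 | (2R)‑2‑methylbutanoyl chloride | CC[C@@H](C)C(Cl)=O
F2 | step 10 | (2R)‑2‑methyl‑1‑(2,4,6‑trihydroxy‑3‑methylphenyl)butan‑1‑one | CC[C@@H](C)C(=O)c1c(O)cc(O)c(C)c1O
F3 | step 10 | (2R)‑1‑(2,6‑dihydroxy‑4‑methoxy‑3‑methylphenyl)‑2‑methylbutan‑1‑one | CC[C@@H](C)C(=O)c1c(O)cc(OC)c(C)c1O
F4 | step 5 | 2,4,6‑trihydroxy‑3‑methylbenzaldehyde | Cc1c(O)cc(O)c(C=O)c1O
F5 | step 4 | (2R)‑2‑methylbutanal | CC[C@@H](C)C=O
F6 | step 4 | 4‑hydroxy‑6‑[(3R)‑2‑hydroxy‑3‑methylpentyl]‑5‑methyl‑2H‑pyran‑2‑one (carbinol epimers) | CC[C@@H](C)C(O)CC1=C(C)C(O)=CC(=O)O1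
F7 | step 8 | 5,7‑bis(benzyloxy)‑8‑(hydroxymethyl)‑2,2,6‑trimethylchroman‑4‑one | CC1(C)CC(=O)c2c(OCc3ccccc3)c(C)c(OCc3ccccc3)c(CO)c2O1
F8 | step 9 | (2R)‑1‑[3‑{[5,7‑bis(benzyloxy)‑2,2,6‑trimethyl‑4‑oxochroman‑8‑yl]methyl}‑2,4,6‑trihydroxy‑5‑methylphenyl]‑2‑methylbutan‑1‑one | CC[C@@H](C)C(=O)c1c(O)c(C)c(O)c(Cc2c(OCc3ccccc3)c(C)c(OCc3ccccc3)c3c2OC(C)(C)CC3=O)c1O
A1 | alternative 1 | 5‑(benzyloxy)‑2‑{[2,4‑bis(benzyloxy)‑6‑methoxy‑5‑methylphenyl]methyl}‑4‑methyl‑3‑[(triisopropylsilyl)oxy]phenol | Oc1cc(OCc2ccccc2)c(C)c(O[Si](C(C)C)(C(C)C)C(C)C)c1Cc1c(OCc2ccccc2)cc(OCc2ccccc2)c(C)c1OC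
A2 | alternative 1 | 3‑(benzyloxy)‑2‑methylcyclobut‑2‑en‑1‑one | CC1=C(OCc2ccccc2)CC1=O
A3 | alternative 1 | ({3‑[2,4‑bis(benzyloxy)‑6‑methoxy‑5‑methylphenyl]prop‑1‑yn‑1‑yl}oxy)triisopropylsilane | CC(C)[Si](OC#CCc1c(OCc2ccccc2)cc(OCc2ccccc2)c(C)c1OC)(C(C)C)C(C)C
A4 | alternative 2 | (2R)‑1‑[2,6‑bis(benzyloxy)‑3‑{[5,7‑bis(benzyloxy)‑2,2,6‑trimethyl‑2H‑chromen‑8‑yl]methyl}‑4‑methoxy‑5‑methylphenyl]‑2‑methylbutan‑1‑one | CC[C@@H](C)C(=O)c1c(OCc2ccccc2)c(C)c(OC)c(Cc2c(OCc3ccccc3)c(C)c(OCc3ccccc3)c3C=CC(C)(C)Oc23)c1OCc1ccccc1
A5 | alternative 2 | (2R)‑1‑[2,6‑bis(benzyloxy)‑3‑({2,4‑bis(benzyloxy)‑3‑methyl‑6‑[(2‑methylbut‑3‑yn‑2‑yl)oxy]phenyl}methyl)‑4‑methoxy‑5‑methylphenyl]‑2‑methylbutan‑1‑one | CC[C@@H](C)C(=O)c1c(OCc2ccccc2)c(C)c(OC)c(Cc2c(OCc3ccccc3)c(C)c(OCc3ccccc3)cc2OC(C)(C)C#C)c1OCc1ccccc1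
A6 | alternative 3 | (2R)‑1‑[3‑{[5,7‑bis(benzyloxy)‑2,2,6‑trimethyl‑4‑oxochroman‑8‑yl]methyl}‑2‑ethoxy‑6‑hydroxy‑4‑methoxy‑5‑methylphenyl]‑2‑methylbutan‑1‑one | CC[C@@H](C)C(=O)c1c(O)c(C)c(OC)c(Cc2c(OCc3ccccc3)c(C)c(OCc3ccccc3)c3c2OC(C)(C)CC3=O)c1OCC
A7 | alternative 3 | 3‑{[5,7‑bis(benzyloxy)‑2,2,6‑trimethyl‑4‑oxochroman‑8‑yl]methyl}‑4‑methoxy‑5‑methyl‑2H‑pyran‑2,6(3H)‑dione | CC1=C(OC)C(Cc2c(OCc3ccccc3)c(C)c(OCc3ccccc3)c3c2OC(C)(C)CC3=O)C(=O)OC1=O
A8 | alternative 3 | (4R)‑1‑ethoxy‑4‑methylhex‑1‑yn‑3‑one | CC[C@@H](C)C(=O)C#COCC
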